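The route rests on disconnecting all four C–Br bonds at once. Every brominated carbon lies ortho or para to an oxygen: on the hydroquinone ring (ring A) C3 and C5 flank the C4 oxygen that ends as OMe, and on the phenoxy ring (ring B) C2′ and C4′ are ortho and para to the bridging ether oxygen. One electrophilic bromination therefore installs all four halogens on a bromine-free diaryl ether, 4-hydroxy-2-phenoxyphenyl pivalate, whose free C4 phenol steers ring A and whose C1 ester keeps C6 as CH and blocks quinone formation. The precursor comes from 2-phenoxyphenol by Elbs oxidation; methylation and ester cleavage finish the synthesis.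

Key step: step 3

Remark on the chemistry: the target has no stereocentre and no configurationally stable axis, so it is achiral and no stereocontrol is needed. Ring A is numbered from the carbon bearing the ester or free hydroxyl oxygen (C1), with the aryloxy carbon as C2. Ring B is primed, with C1′ on the ether oxygen.

Step 1
Reactants: 1 2-phenoxyphenol; 2 potassium persulfate
Product: 3 potassium 4-hydroxy-3-phenoxyphenyl sulfate
Conditions: K2S2O8 (1.0 equiv), 10% aq KOH, 10–20 °C; neutralise to pH 7, wash out unreacted 1 with Et2O, concentrate
Reagents that add atoms: potassium persulfate, [K+].[K+].[O-]S(=O)(=O)OOS(=O)(=O)[O-]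
Why: Elbs persulfate oxidation, in which the phenoxide attacks a peroxide oxygen of peroxodisulfate through its free para carbon and tautomerises, so the new oxygen should arrive para to the hydroxyl and already masked as a sulfate.

Step 2
Reactants: 3 potassium 4-hydroxy-3-phenoxyphenyl sulfate; 4 pivaloyl chloride
Product: 6 4-hydroxy-2-phenoxyphenyl pivalate, via O-pivaloyl aryl sulfate potassium salt 5 (not isolated)
Conditions: PivCl (2 equiv), aq KOH (pH ca. 11)/THF, 0 °C; then aq HCl to pH < 1, 50 °C
Reagents that add atoms: pivaloyl chloride, CC(C)(C)C(Cl)=O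
Why: Schotten–Baumann acylation of the only free phenoxide, then acid-catalysed hydrolysis of the aryl sulfate monoester by S–O cleavage, which a hindered aryl pivalate should survive.

Step 3
Reactants: 6 4-hydroxy-2-phenoxyphenyl pivalate; 7 bromine
Product: 8 3,5-dibromo-2-(2,4-dibromophenoxy)-4-hydroxyphenyl pivalate
Conditions: Br2 (4.2 equiv), AcOH, 20 °C then 50 °C, dark; aq NaHSO3 quench
Reagents that add atoms: bromine, BrBr
Why: Each C–Br bond should form by electrophilic aromatic substitution, bromine adding to give a Wheland (arenium) intermediate that loses its proton as HBr. The closest known reaction types are the ortho,ortho-dibromination of para-substituted phenols and the para-then-ortho bromination of diaryl ethers such as diphenyl ether. No ring is closed and no stereocentre is created. The selectivity required is C3 and C5 but not C6 on ring A, and C4′ plus one ortho carbon (C2′) but not C6′ on ring B. On ring A it is secured by the free C4 hydroxyl, which activates only its two ortho carbons (C5 is also para to the ether oxygen), while C6 is meta to both the hydroxyl and the ether oxygen and ortho only to the weakly donating, bulky pivaloyloxy group; on ring B it is secured by the limited charge of bromine and by the deactivation that two bromines impose on C6′, and the C1 ester also keeps the hydroquinone from being oxidised to a quinone.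

Step 4
Reactants: 8 3,5-dibromo-2-(2,4-dibromophenoxy)-4-hydroxyphenyl pivalate; 9 iodomethane
Product: 10 3,5-dibromo-2-(2,4-dibromophenoxy)-4-methoxyphenyl pivalate
Conditions: MeI (3 equiv), K2CO3 (1.5 equiv), acetone, 40 °C
Reagents that add atoms: iodomethane, CI
Why: Williamson O-methylation; the acidic 2,6-dibromophenol is fully deprotonated by carbonate, the small electrophile should tolerate the two flanking bromines, and anhydrous carbonate in acetone should leave the aryl pivalate intact.

Step 5
Reactants: 10 3,5-dibromo-2-(2,4-dibromophenoxy)-4-methoxyphenyl pivalate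
Product: 11 3,5-dibromo-2-(2,4-dibromophenoxy)-4-methoxyphenol
Conditions: NaOMe (2 equiv), MeOH/THF, 0 °C to rt; aq HCl
Reagents that add atoms: none
Why: Methoxide transesterification of an aryl ester, which should be fast because the electron-poor phenoxide is a good leaving group, while the aryl bromides, the methyl ether and the diaryl ether are inert to methoxide at room temperature.

Compound list
1 | 2-phenoxyphenol | Oc1ccccc1Oc1ccccc1 | starting material
2 | potassium persulfate (potassium peroxodisulfate) | [K+].[K+].[O-]S(=O)(=O)OOS(=O)(=O)[O-] | starting material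
3 | potassium 4-hydroxy-3-phenoxyphenyl sulfate | [K+].[O-]S(=O)(=O)Oc1ccc(O)c(Oc2ccccc2)c1 | intermediate
4 | pivaloyl chloride | CC(C)(C)C(Cl)=O | starting material
5 | potassium 3-phenoxy-4-(pivaloyloxy)phenyl sulfate | [K+].[O-]S(=O)(=O)Oc1ccc(OC(=O)C(C)(C)C)c(Oc2ccccc2)c1 | intermediate
6 | 4-hydroxy-2-phenoxyphenyl pivalate | CC(C)(C)C(=O)Oc1ccc(O)cc1Oc1ccccc1 | intermediate
7 | bromine | BrBr | starting material
8 | 3,5-dibromo-2-(2,4-dibromophenoxy)-4-hydroxyphenyl pivalate | CC(C)(C)C(=O)Oc1cc(Br)c(O)c(Br)c1Oc1ccc(Br)cc1Br | intermediate
9 | iodomethane | CI | starting material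
10 | 3,5-dibromo-2-(2,4-dibromophenoxy)-4-methoxyphenyl pivalate | CC(C)(C)C(=O)Oc1cc(Br)c(OC)c(Br)c1Oc1ccc(Br)cc1Br | intermediate
11 | 3,5-dibromo-2-(2,4-dibromophenoxy)-4-methoxyphenol | COc1c(Br)cc(O)c(Oc2ccc(Br)cc2Br)c1Br | target

Total step count: 5
Longest linear sequence: 5 steps (1 → 3 → 6 → 8 → 10 → 11)

Steps most likely to fail

Step 3 (fourfold bromination). The last substitution, at C2′ of the already para-brominated ring B, may stall under conditions mild enough to spare the free phenol. Forcing it may instead cause over-bromination at C6′ or C6, or ipso attack and oxidative breakdown of ring A. Fallback, from 6 and back at 10: the halogenation is divided around the O-methylation. Compound 6 is treated with three equivalents of bromine in buffered acetic acid at room temperature (Br2, NaOAc, AcOH), which should give 3,5-dibromo-2-(4-bromophenoxy)-4-hydroxyphenyl pivalate F1. The phenol is then methylated (MeI, K2CO3, acetone) to 3,5-dibromo-2-(4-bromophenoxy)-4-methoxyphenyl pivalate F2, which no longer carries an oxidisable phenol. The remaining ortho bromine on ring B is then introduced by Lewis-acid-catalysed bromination (Br2, cat. FeBr3, CH2Cl2, 0 °C to rt). This should deliver 10, and the route continues with step 5.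

Step 1 (Elbs oxidation). Conversion may stay low, and the electron-rich phenoxide may be over-oxidised or oxidatively coupled to dark polymeric material; separating the sulfate salt from inorganic salts may also be troublesome. Fallback, from 1 and back at 6: the para oxygen is introduced through a carbon–boron bond. Para-selective monobromination of 1 (NBS, MeCN, 0 °C) should give 4-bromo-2-phenoxyphenol F3. Acylation (PivCl, Et3N, cat. DMAP, CH2Cl2) then gives 4-bromo-2-phenoxyphenyl pivalate F4. Miyaura borylation (B2pin2, Pd(dppf)Cl2, KOAc, dioxane, 85 °C) gives 2-phenoxy-4-(4,4,5,5-tetramethyl-1,3,2-dioxaborolan-2-yl)phenyl pivalate F5. Ipso-hydroxylation of the boronate under non-basic conditions (Oxone, acetone/H2O, 0 °C) should then give 6 with the pivalate intact, and the route continues with step 3.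

Step 2 (acylation and sulfate cleavage in one pot). Hydrolysis of the acyl chloride in water may outrun acylation of the hindered phenoxide, or the pivalate may be lost during the acidic sulfate cleavage; either process leads toward the unprotected hydroquinone. Fallback, from 3 and back at 6: the two hydroxyls are differentiated by steric hindrance with a temporary silyl group. Acid hydrolysis of 3 (aq HCl, 60 °C, under N2) gives 2-phenoxybenzene-1,4-diol F6. Silylation with a bulky chloride (TIPSCl 1.0 equiv, imidazole, CH2Cl2/DMF, 0 °C) should occur at the unhindered C4 hydroxyl to give 2-phenoxy-4-[(triisopropylsilyl)oxy]phenol F7. The remaining hydroxyl next to the phenoxy group is acylated (PivCl, Et3N, cat. DMAP, CH2Cl2) to 2-phenoxy-4-[(triisopropylsilyl)oxy]phenyl pivalate F8. Desilylation under non-basic conditions (HF·pyridine, THF, 0 °C) should then give 6, and the route continues with step 3.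

Further compounds
F1 | step 3 | 3,5-dibromo-2-(4-bromophenoxy)-4-hydroxyphenyl pivalate | CC(C)(C)C(=O)Oc1cc(Br)c(O)c(Br)c1Oc1ccc(Br)cc1
F2 | step 3 | 3,5-dibromo-2-(4-bromophenoxy)-4-methoxyphenyl pivalate | CC(C)(C)C(=O)Oc1cc(Br)c(OC)c(Br)c1Oc1ccc(Br)cc1
F3 | step 1 | 4-bromo-2-phenoxyphenol | Oc1ccc(Br)cc1Oc1ccccc1
F4 | step 1 | 4-bromo-2-phenoxyphenyl pivalate | CC(C)(C)C(=O)Oc1ccc(Br)cc1Oc1ccccc1
F5 | step 1 | 2-phenoxy-4-(4,4,5,5-tetramethyl-1,3,2-dioxaborolan-2-yl)phenyl pivalate | CC(C)(C)C(=O)Oc1ccc(B2OC(C)(C)C(C)(C)O2)cc1Oc1ccccc1
F6 | step 2 | 2-phenoxybenzene-1,4-diol | Oc1ccc(O)c(Oc2ccccc2)c1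
F7 | step 2 | 2-phenoxy-4-[(triisopropylsilyl)oxy]phenol | CC(C)[Si](Oc1ccc(O)c(Oc2ccccc2)c1)(C(C)C)C(C)C
F8 | step 2 | 2-phenoxy-4-[(triisopropylsilyl)oxy]phenyl pivalate | CC(C)(C)C(=O)Oc1ccc(O[Si](C(C)C)(C(C)C)C(C)C)cc1Oc1ccccc1
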